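**Plan**

- Retrosynthetic cuts, in order: the two MOM acetals; the C8–CO bond (aryl iodide + CO + 2-methylprop-1-enyl stannane); C3–C4 of ring C; the O1–C2 ether bond; the C6–CH2 bond to the pyrone; the pyrone ring into 3-pentanone and malonyl dichloride.
- Feature used: in ring C, C3 is a lone methylene between the C4 ketone and the O1-bound stereocentre C2(H)Ph. With C4 masked as a silyl enol ether and C2 as a 1-phenylallyl aryl ether, C3–C4 becomes an alkene that metathesis can close.
- Forward order: pyrone ring (steps 1–2); methylene bridge to ring A of phloroacetophenone (step 5); allyl ether (step 7); ring C by metathesis (step 9); C8 acyl chain (steps 11–12); deprotection (step 13).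
- Stereochemistry: the only stereocentre, C2 (S), is set in step 7 by iridium/phosphoramidite-catalysed branched allylic etherification and is carried through unchanged.

Key step: step 9

Remark on locants: flavanone locants (O1, C2, C3, C4, C4a, C5–C8, C8a) are used from ring closure onwards and primed acetophenone locants before it; 2'-OH is the phenol next to the pyronylmethyl group and 6'-OH the one next to the free C5'–H.
Assumption: the (Sa,Sc,Sc) phosphoramidite series is taken to deliver the S ether (the antipodal ligand would give R).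
Assumption: the alkenylstannane of step 12 is taken as a catalogue reagent.

**Route**

Step 1
Reactants: 1 3-pentanone
Product: 2 trimethyl(pent-2-en-3-yloxy)silane (E/Z mixture)
Conditions: TMSCl, Et3N, DMF, 80 °C
Reagents that add atoms: chlorotrimethylsilane, C[Si](C)(C)Cl
Why: Thermodynamic silyl enol ether formation on a symmetrical ketone can give only one regioisomer, and the E/Z ratio does not matter because the geometry disappears in the pyrone.

Step 2
Reactants: 2 trimethyl(pent-2-en-3-yloxy)silane; 3 malonyl dichloride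
Product: 5 6-ethyl-4-hydroxy-5-methyl-2H-pyran-2-one, via 4-methyl-3,5-dioxoheptanoyl chloride 4 (not isolated)
Conditions: Et2O, −78 °C to rt
Reagents that add atoms: none
Why: In this pyrone synthesis from a silyl enol ether and malonyl dichloride, C-acylation gives the diketo acid chloride, whose enol oxygen then closes onto the second acid chloride to give the lactone that tautomerises to the 4-hydroxy-2-pyrone.

Step 3
Reactants: 5 6-ethyl-4-hydroxy-5-methyl-2H-pyran-2-one
Product: 6 3-[(dimethylamino)methyl]-6-ethyl-4-hydroxy-5-methyl-2H-pyran-2-one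
Conditions: Me2N=CH2+ I−, Et3N, CH2Cl2, 0 °C to rt
Reagents that add atoms: N,N-dimethylmethyleneiminium iodide (Eschenmoser's salt), C=[N+](C)C.[I-]
Why: In this Mannich reaction C3 is the only nucleophilic carbon of the vinylogous acid and adds to the preformed iminium ion, which avoids free formaldehyde that would bridge two pyrones.

Step 4
Reactants: 7 (E)-cinnamyl alcohol
Product: 8 (E)-cinnamyl methyl carbonate
Conditions: ClCO2Me, pyridine, CH2Cl2, 0 °C
Reagents that add atoms: methyl chloroformate, COC(=O)Cl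
Why: Standard O-acylation of a primary allylic alcohol with a chloroformate supplies the carbonate leaving group needed for allyliridium formation.

Step 5
Reactants: 6 3-[(dimethylamino)methyl]-6-ethyl-4-hydroxy-5-methyl-2H-pyran-2-one; 9 2',4',6'-trihydroxyacetophenone (3 equiv)
Product: 11 1-[2,4,6-trihydroxy-3-{[6-ethyl-4-hydroxy-5-methyl-2-oxo-2H-pyran-3-yl]methyl}phenyl]ethanone, via 6-ethyl-5-methyl-3-methylidene-2H-pyran-2,4(3H)-dione 10 (not isolated)
Conditions: 1,4-dioxane, 80 °C, N2 sweep
Reagents that add atoms: none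
Why: Thermal loss of dimethylamine from the Mannich base gives a quinone-methide-like methylidene pyrandione that is trapped by Michael-type C-alkylation (carba-Betti reaction) at the equivalent C3'/C5' positions of the acylphloroglucinol, with excess 9 holding back double alkylation.

Step 6
Reactants: 11 1-[2,4,6-trihydroxy-3-{[6-ethyl-4-hydroxy-5-methyl-2-oxo-2H-pyran-3-yl]methyl}phenyl]ethanone
Product: 12 1-[2,6-dihydroxy-4-(methoxymethoxy)-3-{[6-ethyl-4-(methoxymethoxy)-5-methyl-2-oxo-2H-pyran-3-yl]methyl}phenyl]ethanone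
Conditions: MOMCl (2.05 equiv), i-Pr2NEt, CH2Cl2, −20 to 0 °C
Reagents that add atoms: chloromethyl methyl ether, COCCl
Why: O-Alkylation follows acidity, so the pyrone vinylogous acid and the non-chelated 4'-phenol should be capped first while the two ortho phenols, held by the acetyl carbonyl and far less acidic, stay free.

Step 7
Reactants: 12 1-[2,6-dihydroxy-4-(methoxymethoxy)-3-{[6-ethyl-4-(methoxymethoxy)-5-methyl-2-oxo-2H-pyran-3-yl]methyl}phenyl]ethanone; 8 (E)-cinnamyl methyl carbonate
Product: 14 1-[2-hydroxy-4-(methoxymethoxy)-3-{[6-ethyl-4-(methoxymethoxy)-5-methyl-2-oxo-2H-pyran-3-yl]methyl}-6-{[(1S)-1-phenylprop-2-en-1-yl]oxy}phenyl]ethanone, via sodium 6'-phenolate of the bis-MOM diol 13 (not isolated)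
Conditions: NaH (1.0 equiv), THF, 0 °C; then [Ir(cod)Cl]2 (2 mol%), (Sa,Sc,Sc)-O,O'-(1,1'-binaphthalene-2,2'-diyl) N,N-bis(1-phenylethyl)phosphoramidite (4 mol%), THF, 45 °C
Reagents that add atoms: none
Why: In this iridium-catalysed asymmetric allylic etherification the aryloxide attacks the phenyl-bearing terminus of the cyclometallated allyliridium phosphoramidite complex to give the branched ether with C2 set as S by the ligand, and of the two ortho oxygens the 6'-one, flanked by hydrogen and not by the pyronylmethyl group, should react while the 2'-OH stays chelated.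

Step 8
Reactants: 14 1-[2-hydroxy-4-(methoxymethoxy)-3-{[6-ethyl-4-(methoxymethoxy)-5-methyl-2-oxo-2H-pyran-3-yl]methyl}-6-{[(1S)-1-phenylprop-2-en-1-yl]oxy}phenyl]ethanone
Product: 15 tert-butyldimethylsilyl enol ether of 1-[2-(tert-butyldimethylsilyloxy)-4-(methoxymethoxy)-3-{[6-ethyl-4-(methoxymethoxy)-5-methyl-2-oxo-2H-pyran-3-yl]methyl}-6-{[(1S)-1-phenylprop-2-en-1-yl]oxy}phenyl]ethanone
Conditions: TBSOTf (3 equiv), Et3N (5 equiv), CH2Cl2, 0 °C to rt
Reagents that add atoms: tert-butyldimethylsilyl trifluoromethanesulfonate, CC(C)(C)[Si](C)(C)OS(=O)(=O)C(F)(F)F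
Why: Soft enolisation with a silyl triflate and amine turns the methyl ketone into its only possible enol ether and silylates the hindered chelated phenol in the same operation, while the acetals and the allylic ether are inert to the amine-buffered reagent.

Step 9
Reactants: 15 tert-butyldimethylsilyl enol ether of 1-[2-(tert-butyldimethylsilyloxy)-4-(methoxymethoxy)-3-{[6-ethyl-4-(methoxymethoxy)-5-methyl-2-oxo-2H-pyran-3-yl]methyl}-6-{[(1S)-1-phenylprop-2-en-1-yl]oxy}phenyl]ethanone
Product: 16 (2S)-4,5-bis(tert-butyldimethylsilyloxy)-6-{[6-ethyl-4-(methoxymethoxy)-5-methyl-2-oxo-2H-pyran-3-yl]methyl}-7-(methoxymethoxy)-2-phenyl-2H-chromene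
Conditions: second-generation Grubbs catalyst RuCl2(=CHPh)(PCy3)(H2IMes) (10 mol%), 1,4-benzoquinone (20 mol%), degassed toluene (0.005 M), 70 °C, Ar sparge
Reagents that add atoms: none
Why: Ring-closing olefin metathesis of a silyl enol ether with a terminal alkene: the ruthenium benzylidene exchanges onto the unhindered vinyl group of the allyl ether, the new alkylidene adds [2+2] across the 1,1-disubstituted enol ether CH2=C(OTBS)Ar, and cycloreversion of the ruthenacyclobutane releases the C3=C4 bond and a ruthenium methylidene that turns over with loss of ethene. The closest known reaction type is silyl enol ether–ene ring-closing metathesis, established for 4-silyloxy-1,2-dihydroquinolines and for carbocyclic and oxacyclic silyl enol ethers, here with oxygen in place of nitrogen in the tether. Ring C closes as a six-membered ring with the new double bond endocyclic, the two alkenes being held close by the aromatic C4a–C8a bond and O1. No stereocentre is created, and C2 sits next to the reacting vinyl group and keeps its S configuration as long as no ruthenium hydride migrates the allyl double bond, which benzoquinone, ethene removal and high dilution are meant to prevent. The step needs initiation at the monosubstituted alkene and closure onto the enol ether in preference to intermolecular metathesis, and the substrate secures this because its only other alkenes are the tetrasubstituted, conjugated pyrone double bonds, which are inert to the catalyst.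

Step 10
Reactants: 16 (2S)-4,5-bis(tert-butyldimethylsilyloxy)-6-{[6-ethyl-4-(methoxymethoxy)-5-methyl-2-oxo-2H-pyran-3-yl]methyl}-7-(methoxymethoxy)-2-phenyl-2H-chromene
Product: 17 (2S)-6-{[6-ethyl-4-(methoxymethoxy)-5-methyl-2-oxo-2H-pyran-3-yl]methyl}-5-hydroxy-7-(methoxymethoxy)-2-phenyl-2,3-dihydro-4H-chromen-4-one
Conditions: HF·pyridine, pyridine, THF, 0 °C to rt
Reagents that add atoms: none
Why: Desilylation with a mildly acidic fluoride source cleaves the aryl silyl ether and hydrolyses the silyl enol ether by protonation at C3, so no free C4 enolate forms that could open ring C by β-elimination of O1 and scramble C2.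

Step 11
Reactants: 17 (2S)-6-{[6-ethyl-4-(methoxymethoxy)-5-methyl-2-oxo-2H-pyran-3-yl]methyl}-5-hydroxy-7-(methoxymethoxy)-2-phenyl-2,3-dihydro-4H-chromen-4-one
Product: 18 (2S)-6-{[6-ethyl-4-(methoxymethoxy)-5-methyl-2-oxo-2H-pyran-3-yl]methyl}-5-hydroxy-8-iodo-7-(methoxymethoxy)-2-phenyl-2,3-dihydro-4H-chromen-4-one
Conditions: NIS (1.05 equiv), DMF, 0 °C to rt, dark
Reagents that add atoms: N-iodosuccinimide, O=C1CCC(=O)N1I
Why: Electrophilic aromatic iodination can go only to C8, the single unsubstituted position of ring A, which is para to the free 5-OH and ortho to two ether oxygens.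

Step 12
Reactants: 18 (2S)-6-{[6-ethyl-4-(methoxymethoxy)-5-methyl-2-oxo-2H-pyran-3-yl]methyl}-5-hydroxy-8-iodo-7-(methoxymethoxy)-2-phenyl-2,3-dihydro-4H-chromen-4-one; 19 tributyl(2-methylprop-1-en-1-yl)stannane
Product: 20 (2S)-6-{[6-ethyl-4-(methoxymethoxy)-5-methyl-2-oxo-2H-pyran-3-yl]methyl}-5-hydroxy-7-(methoxymethoxy)-8-(3-methylbut-2-enoyl)-2-phenyl-2,3-dihydro-4H-chromen-4-one
Conditions: Pd2(dba)3 (5 mol%), AsPh3 (20 mol%), CO (3 atm), NMP, 65 °C
Reagents that add atoms: carbon monoxide, [C-]#[O+]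
Why: In this carbonylative Stille coupling zerovalent palladium adds oxidatively to the aryl iodide, CO inserts into the hindered aryl–palladium bond, and transmetalation with the alkenylstannane followed by reductive elimination gives the aryl alkenyl ketone under neutral conditions that spare the flavanone and C2.

Step 13
Reactants: 20 (2S)-6-{[6-ethyl-4-(methoxymethoxy)-5-methyl-2-oxo-2H-pyran-3-yl]methyl}-5-hydroxy-7-(methoxymethoxy)-8-(3-methylbut-2-enoyl)-2-phenyl-2,3-dihydro-4H-chromen-4-one
Product: 21 (2S)-6-[(6-ethyl-4-hydroxy-5-methyl-2-oxo-2H-pyran-3-yl)methyl]-5,7-dihydroxy-8-(3-methylbut-2-enoyl)-2-phenyl-2,3-dihydro-4H-chromen-4-one (CNP0311807.1)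
Conditions: HCl (2 M), MeOH/THF, 0 °C to rt, stopped at full conversion
Reagents that add atoms: none
Why: Acid-catalysed acetal cleavage should be fast at room temperature because one MOM group is a vinylogous ester acetal and the other sits ortho to the new aryl ketone, which leaves little time for acid-promoted oxa-Michael closure of the enone onto O7 and none for opening of ring C.

**Compound list**

1 | 3-pentanone | CCC(=O)CC | starting material
2 | trimethyl(pent-2-en-3-yloxy)silane (E/Z mixture) | CC=C(CC)O[Si](C)(C)C | intermediate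
3 | malonyl dichloride | O=C(Cl)CC(=O)Cl | starting material
4 | 4-methyl-3,5-dioxoheptanoyl chloride (racemic, not isolated) | CCC(=O)C(C)C(=O)CC(=O)Cl | intermediate
5 | 6-ethyl-4-hydroxy-5-methyl-2H-pyran-2-one | CCc1oc(=O)cc(O)c1C | intermediate
6 | 3-[(dimethylamino)methyl]-6-ethyl-4-hydroxy-5-methyl-2H-pyran-2-one | CCc1oc(=O)c(CN(C)C)c(O)c1C | intermediate
7 | (E)-cinnamyl alcohol | OC/C=C/c1ccccc1 | starting material
8 | (E)-cinnamyl methyl carbonate | COC(=O)OC/C=C/c1ccccc1 | intermediate
9 | 2',4',6'-trihydroxyacetophenone | CC(=O)c1c(O)cc(O)cc1O | starting material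
10 | 6-ethyl-5-methyl-3-methylidene-2H-pyran-2,4(3H)-dione (not isolated) | CCC1=C(C)C(=O)C(=C)C(=O)O1 | intermediate
11 | 1-[2,4,6-trihydroxy-3-{[6-ethyl-4-hydroxy-5-methyl-2-oxo-2H-pyran-3-yl]methyl}phenyl]ethanone | CCc1oc(=O)c(Cc2c(O)cc(O)c(C(C)=O)c2O)c(O)c1C | intermediate
12 | 1-[2,6-dihydroxy-4-(methoxymethoxy)-3-{[6-ethyl-4-(methoxymethoxy)-5-methyl-2-oxo-2H-pyran-3-yl]methyl}phenyl]ethanone | CCc1oc(=O)c(Cc2c(OCOC)cc(O)c(C(C)=O)c2O)c(OCOC)c1C | intermediate
13 | sodium 6'-phenolate of 12 (not isolated) | [Na+].CCc1oc(=O)c(Cc2c(OCOC)cc([O-])c(C(C)=O)c2O)c(OCOC)c1C | intermediate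
14 | 1-[2-hydroxy-4-(methoxymethoxy)-3-{[6-ethyl-4-(methoxymethoxy)-5-methyl-2-oxo-2H-pyran-3-yl]methyl}-6-{[(1S)-1-phenylprop-2-en-1-yl]oxy}phenyl]ethanone | CCc1oc(=O)c(Cc2c(OCOC)cc(O[C@@H](C=C)c3ccccc3)c(C(C)=O)c2O)c(OCOC)c1C | intermediate
15 | tert-butyldimethylsilyl enol ether of 1-[2-(tert-butyldimethylsilyloxy)-4-(methoxymethoxy)-3-{[6-ethyl-4-(methoxymethoxy)-5-methyl-2-oxo-2H-pyran-3-yl]methyl}-6-{[(1S)-1-phenylprop-2-en-1-yl]oxy}phenyl]ethanone | CCc1oc(=O)c(Cc2c(OCOC)cc(O[C@@H](C=C)c3ccccc3)c(C(=C)O[Si](C)(C)C(C)(C)C)c2O[Si](C)(C)C(C)(C)C)c(OCOC)c1C | intermediate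
16 | (2S)-4,5-bis(tert-butyldimethylsilyloxy)-6-{[6-ethyl-4-(methoxymethoxy)-5-methyl-2-oxo-2H-pyran-3-yl]methyl}-7-(methoxymethoxy)-2-phenyl-2H-chromene | CCc1oc(=O)c(Cc2c(OCOC)cc3c(c2O[Si](C)(C)C(C)(C)C)C(O[Si](C)(C)C(C)(C)C)=C[C@@H](c2ccccc2)O3)c(OCOC)c1C | intermediate
17 | (2S)-6-{[6-ethyl-4-(methoxymethoxy)-5-methyl-2-oxo-2H-pyran-3-yl]methyl}-5-hydroxy-7-(methoxymethoxy)-2-phenyl-2,3-dihydro-4H-chromen-4-one | CCc1oc(=O)c(Cc2c(OCOC)cc3c(c2O)C(=O)C[C@@H](c2ccccc2)O3)c(OCOC)c1C | intermediate
18 | (2S)-6-{[6-ethyl-4-(methoxymethoxy)-5-methyl-2-oxo-2H-pyran-3-yl]methyl}-5-hydroxy-8-iodo-7-(methoxymethoxy)-2-phenyl-2,3-dihydro-4H-chromen-4-one | CCc1oc(=O)c(Cc2c(OCOC)c(I)c3c(c2O)C(=O)C[C@@H](c2ccccc2)O3)c(OCOC)c1C | intermediate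
19 | tributyl(2-methylprop-1-en-1-yl)stannane | CCCC[Sn](CCCC)(CCCC)C=C(C)C | starting material
20 | (2S)-6-{[6-ethyl-4-(methoxymethoxy)-5-methyl-2-oxo-2H-pyran-3-yl]methyl}-5-hydroxy-7-(methoxymethoxy)-8-(3-methylbut-2-enoyl)-2-phenyl-2,3-dihydro-4H-chromen-4-one | CCc1oc(=O)c(Cc2c(OCOC)c(C(=O)C=C(C)C)c3c(c2O)C(=O)C[C@@H](c2ccccc2)O3)c(OCOC)c1C | intermediate
21 | (2S)-6-[(6-ethyl-4-hydroxy-5-methyl-2-oxo-2H-pyran-3-yl)methyl]-5,7-dihydroxy-8-(3-methylbut-2-enoyl)-2-phenyl-2,3-dihydro-4H-chromen-4-one | CCc1oc(=O)c(Cc2c(O)c(C(=O)C=C(C)C)c3c(c2O)C(=O)C[C@@H](c2ccccc2)O3)c(O)c1C | target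

**Totals**

Total step count: 13.
Longest linear sequence: 12 steps (steps 1–3 and 5–13, from 3-pentanone); 9 steps from 2',4',6'-trihydroxyacetophenone.

**Steps most likely to fail**

1. Step 9. The ruthenium alkylidene formed at the allyl terminus may not engage the twisted enol ether, which is flanked by two ortho substituents. Ruthenium hydride formation with migration of the allyl double bond (which would erase C2) or intermolecular metathesis could then take over. The fallback sets out from 14 and returns at 17. Treating 14 with t-Bu2Si(OTf)2 and Et3N in CH2Cl2 should tie the 2'-oxygen and the enol oxygen into a six-membered ring, giving the cyclic di-tert-butylsilylene enol ether of 14, i.e. 2,2-di-tert-butyl-4-methylidene-4H-1,3,2-benzodioxasiline bearing the 5-[(1S)-1-phenylprop-2-enyloxy], 7-methoxymethoxy and 8-pyronylmethyl groups F1. This tether holds the enol methylene in the plane of ring A and pointing at the allyl ether, and it removes one bulky silyl group from the reacting site. Ring-closing metathesis under the step 9 conditions should then give the silylene-bridged chromene (2S)-4,5-[(di-tert-butylsilanediyl)bis(oxy)]-6-{[6-ethyl-4-(methoxymethoxy)-5-methyl-2-oxo-2H-pyran-3-yl]methyl}-7-(methoxymethoxy)-2-phenyl-2H-chromene F2. HF·pyridine would open the silylene and deliver 17.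

2. Step 7. The chelated aryloxide may attack the allyliridium intermediate slowly and through the wrong oxygen (the flanked 2'-O), or twice, so that site selectivity is lost. The fallback sets out from 9 (with 8 and 6) and returns at 14; it fixes the oxygen pattern by symmetry before the pyrone is attached. Mono-protection of 9 with one equivalent of MOMCl and i-Pr2NEt should give 1-[2,6-dihydroxy-4-(methoxymethoxy)phenyl]ethanone F3, whose two free phenols are equivalent. Iridium-catalysed etherification with 8 under the step 7 conditions should then give 1-[2-hydroxy-4-(methoxymethoxy)-6-{[(1S)-1-phenylprop-2-en-1-yl]oxy}phenyl]ethanone F4, after which the remaining phenol is chelated and unreactive. Heating F4 with Mannich base 6 should alkylate the carbon ortho to the single free phenol in a Betti-type, hydrogen-bond-directed addition to the methylidene pyrandione, giving 1-[2-hydroxy-3-[(6-ethyl-4-hydroxy-5-methyl-2-oxo-2H-pyran-3-yl)methyl]-4-(methoxymethoxy)-6-{[(1S)-1-phenylprop-2-en-1-yl]oxy}phenyl]ethanone F5. MOMCl and i-Pr2NEt would then cap only the acidic pyrone hydroxyl to give 14.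

3. Step 12. After oxidative addition and CO insertion, transmetalation of the β,β-disubstituted alkenylstannane onto the crowded acylpalladium may be slow, so protodeiodination or direct coupling without CO could compete, and prolonged heating could open ring C. The fallback sets out from 17 and returns at 20 without palladium. Vilsmeier–Haack formylation (POCl3, DMF, then aqueous NaOAc) at C8, the only free position of ring A, should give (2S)-6-{[6-ethyl-4-(methoxymethoxy)-5-methyl-2-oxo-2H-pyran-3-yl]methyl}-5-hydroxy-7-(methoxymethoxy)-4-oxo-2-phenyl-3,4-dihydro-2H-chromene-8-carbaldehyde F6. Nozaki–Hiyama–Kishi addition of 1-bromo-2-methylprop-1-ene (CrCl2, catalytic NiCl2, DMF), which is selective for the aldehyde over the C4 ketone, should give the allylic alcohol (2S)-6-{[6-ethyl-4-(methoxymethoxy)-5-methyl-2-oxo-2H-pyran-3-yl]methyl}-5-hydroxy-8-(1-hydroxy-3-methylbut-2-en-1-yl)-7-(methoxymethoxy)-2-phenyl-2,3-dihydro-4H-chromen-4-one F7 as a mixture of carbinol epimers. Oxidation with MnO2 in CH2Cl2 would give 20.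

**Further compounds**

F1 | step 9 | cyclic di-tert-butylsilylene enol ether of 14 (2,2-di-tert-butyl-4-methylidene-4H-1,3,2-benzodioxasiline with 5-[(1S)-1-phenylprop-2-enyloxy], 7-methoxymethoxy and 8-pyronylmethyl groups) | CCc1oc(=O)c(Cc2c(OCOC)cc(O[C@@H](C=C)c3ccccc3)c4C(=C)O[Si](C(C)(C)C)(C(C)(C)C)Oc24)c(OCOC)c1C
F2 | step 9 | (2S)-4,5-[(di-tert-butylsilanediyl)bis(oxy)]-6-{[6-ethyl-4-(methoxymethoxy)-5-methyl-2-oxo-2H-pyran-3-yl]methyl}-7-(methoxymethoxy)-2-phenyl-2H-chromene | CCc1oc(=O)c(Cc2c(OCOC)cc3c4c2O[Si](C(C)(C)C)(C(C)(C)C)OC4=C[C@@H](c2ccccc2)O3)c(OCOC)c1C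
F3 | step 7 | 1-[2,6-dihydroxy-4-(methoxymethoxy)phenyl]ethanone | CC(=O)c1c(O)cc(OCOC)cc1O
F4 | step 7 | 1-[2-hydroxy-4-(methoxymethoxy)-6-{[(1S)-1-phenylprop-2-en-1-yl]oxy}phenyl]ethanone | CC(=O)c1c(O)cc(OCOC)cc1O[C@@H](C=C)c1ccccc1
F5 | step 7 | 1-[2-hydroxy-3-[(6-ethyl-4-hydroxy-5-methyl-2-oxo-2H-pyran-3-yl)methyl]-4-(methoxymethoxy)-6-{[(1S)-1-phenylprop-2-en-1-yl]oxy}phenyl]ethanone | CCc1oc(=O)c(Cc2c(OCOC)cc(O[C@@H](C=C)c3ccccc3)c(C(C)=O)c2O)c(O)c1C
F6 | step 12 | (2S)-6-{[6-ethyl-4-(methoxymethoxy)-5-methyl-2-oxo-2H-pyran-3-yl]methyl}-5-hydroxy-7-(methoxymethoxy)-4-oxo-2-phenyl-3,4-dihydro-2H-chromene-8-carbaldehyde | CCc1oc(=O)c(Cc2c(OCOC)c(C=O)c3c(c2O)C(=O)C[C@@H](c2ccccc2)O3)c(OCOC)c1C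
F7 | step 12 | (2S)-6-{[6-ethyl-4-(methoxymethoxy)-5-methyl-2-oxo-2H-pyran-3-yl]methyl}-5-hydroxy-8-(1-hydroxy-3-methylbut-2-en-1-yl)-7-(methoxymethoxy)-2-phenyl-2,3-dihydro-4H-chromen-4-one (carbinol epimers) | CCc1oc(=O)c(Cc2c(OCOC)c(C(O)C=C(C)C)c3c(c2O)C(=O)C[C@@H](c2ccccc2)O3)c(OCOC)c1C
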